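All runs were computed from invented constants; noise was put on by code.

| flask | L | J | remark | time |
|---|---|---|---|---|
| eta | 0.50 mM | 1.2 equiv | run made earlier |  |
| delta | 0.50 mM | 2.4 equiv | run made earlier |  |
| zeta | 0.50 mM | 4.3 equiv | run made earlier |  |
| birch | 0.50 mM | 1.30 equiv |  | 2.0 min |
| cedar | 0.50 mM | 2.60 equiv |  | 2.0 min |
| oak | 0.50 mM | 5.20 equiv |  | 2.0 min |

| run | time / s | L / % | E / % |
|---|---|---|---|
| eta | 25.0 | 68.5 | 31.2 |
| eta | 50.0 | 59.2 | 41.2 |
| eta | 80.0 | 53.5 | 45.9 |
| eta | 90.0 | 52.7 | 47.5 |
| eta | 120 | 51.2 | 48.8 |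
| delta | 25.0 | 48.3 | 51.6 |
| delta | 50.0 | 35.3 | 64.3 |
| delta | 80.0 | 28.1 | 72.2 |
| delta | 90.0 | 26.4 | 73.5 |
| delta | 120 | 23.1 | 77.4 |
| zeta | 10.0 | 50.8 | 49.4 |
| zeta | 30.0 | 26.2 | 73.4 |
| zeta | 60.0 | 14.8 | 85.6 |
| zeta | 80.0 | 10.9 | 88.5 |
| zeta | 120 | 7.4 | 92.5 |

(readings scatter by 0.3 percentage points)

- part of the L that has reacted at the end, birch
- part of the L that has reacted at the end, cedar
- part of the L that has reacted at the end, oak
- what raising the equivalents of J from its lowest to its highest value here does to the part of the L that has reacted (changes below 5 percentage points count as none) (it falls / it rises / no change)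



- The ratio of J to L sets cedar apart from delta: 2.60 equiv against 2.4 equiv, on the same 0.50 mM of L, and cedar stops at 2.0 min, the time of delta's last reading.
- Delta's L reading of 23.1% at 120 s gives 0.771 as its turnover count, the number of L lifetimes a flask has had, one lifetime reckoned at a J concentration equal to the L charge. This is the integrated second-order term, N = ln[(r − f)/(r(1 − f))]/(r − 1), with r the equivalents of J and f the part of L reacted.
- The count does not grow in step with time: delta had 0.347 by 25.0 s, already half of its count at 120 s.
- At 120 s, eta reads 0.737 and zeta 0.716, so the count moves little across a wide range of ratios at this L charge.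
- My reckoning carries delta's count to cedar and solves for f, giving 79.8%. That figure lies above delta's reacted part of 76.9%, since the reckoning holds the count and raises the ratio.
- Eta's count gives birch 51.7%, and zeta's gives oak 96.0%; oak's ratio lies above zeta's, so that figure reaches past the runs.
- The forecast, working with “a rate constant that fades over time” and a common count of 0.74, gives 52%, 79% and 96%, and says it rises. On cedar it stands slightly below my figure.
- The flasks give 52.4% for birch, 79.6% for cedar and 95.3% for oak, so the reacted part: it rises, by 43 percentage points.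

    J ⇌ X (K = 0.360, k = 0.0920 s⁻¹)
    J + D ⇌ Z, settled at all times (K = 3.50 × 10⁶ M⁻¹)
    L + J → D + E (k = 57.0 M⁻¹ s⁻¹)
    J → G (k = 6.10 × 10⁻⁵ s⁻¹)
    2 J → Q (k = 18.0 M⁻¹ s⁻¹)

Read back as a count, cedar's result gives 0.765, beside delta's 0.771. Now take oak read early, at 30 s, with one setting changed. Zeta at 30.0 s reads a count of 0.349, half of its own 0.716 at 120 s in a quarter of the time. Solved at oak's 5.20 equiv, that count gives 80.5%. Oak read at 30 s gives 78.9%, with 21% of its L and 20% of its J still unbound.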